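**Retrosynthetic overview**
- The route rests on ring D, a 2,2-dimethyl-3,4-dihydro-2H-pyran fused to ring B. Its benzylic CH2 (C4'') is bonded to C3' and its oxygen sits on the neighbouring C4'. This is the retron of an ortho-quinone methide (C3'=CH2, C4'=O) plus isobutene, so C4''–C3'' and O–C2'' are cut together.
- The quinone methide comes from oxidation of a 3'-methyl-4'-hydroxyisoflavone. O2' is the methyl ether of the target, and O6' and O7 are benzyl ethers, so only one quinone methide can form. The benzyl ethers are removed last.
- Ring C is closed by oxidative 1,2-aryl shift of a 2'-hydroxychalcone and acid cyclisation. The chalcone comes from 4-benzyloxy-2-hydroxyacetophenone (ring A) and a fully differentiated ring B aldehyde.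
- The aldehyde comes from symmetric 2-methylphloroglucinol, whose methyl carbon becomes C4''. Formylation needs no regiochemical choice. The three hydroxyls are then told apart: MOM on the para oxygen, benzyl on the unhindered ortho oxygen, methyl on the hindered chelated one.
- Ring order: A and B are bought, C is closed in step 7, D in step 8.

Key step: step 8

Remark: the target has no stereocentre. The E alkene of the chalcone is the only stereochemical element on the way, and the acetal intermediate is racemic. Ring B aldehydes are numbered with the methyl group at C3 throughout. Isobutene is handled as a condensed liquid in a pressure vessel.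

**Route**

Step 1
Reactants: 1 2-methylphloroglucinol
Product: 3 2,4,6-trihydroxy-3-methylbenzaldehyde, via aryl iminium chloride 2 (not isolated)
Conditions: POCl3 (1.1 equiv), DMF (1.2 equiv), EtOAc, 0 °C to rt; then H2O, 70 °C
Reagents that add atoms: N,N-dimethylformamide CN(C)C=O (formyl carbon); water O (formyl oxygen)
Why: Vilsmeier–Haack formylation of a very electron-rich arene whose two free ring positions are equivalent by symmetry, so only one monoaldehyde can form, and the iminium group of 2 deactivates the ring against a second formylation until hydrolysis.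

Step 2
Reactants: 3 2,4,6-trihydroxy-3-methylbenzaldehyde
Product: 4 2,6-dihydroxy-4-(methoxymethoxy)-3-methylbenzaldehyde
Conditions: MOMCl (1.0 equiv), iPr2NEt (1.1 equiv), THF/CH2Cl2, −10 to 0 °C
Reagents that add atoms: chloromethyl methyl ether COCCl
Why: Base-mediated O-alkylation in which the 4-hydroxyl, para to the formyl group, is the most acidic and is not hydrogen-bonded to the carbonyl as the ortho hydroxyls are, so one equivalent of the small electrophile with a hindered amine base should cap it first.

Step 3
Reactants: 4 2,6-dihydroxy-4-(methoxymethoxy)-3-methylbenzaldehyde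
Product: 5 6-(benzyloxy)-2-hydroxy-4-(methoxymethoxy)-3-methylbenzaldehyde
Conditions: BnBr (1.05 equiv), K2CO3 (1.1 equiv), acetone, rt
Reagents that add atoms: benzyl bromide BrCc1ccccc1
Why: Williamson etherification in which the 3-methyl group pushes the 2-hydroxyl into the hydrogen bond with the formyl oxygen and shields it on both sides, so the 6-hydroxyl, with a hydrogen as its other neighbour, should be alkylated, in line with dialkylations of 3-methylphloroacyl compounds that leave the hydroxyl next to the methyl group free.

Step 4
Reactants: 5 6-(benzyloxy)-2-hydroxy-4-(methoxymethoxy)-3-methylbenzaldehyde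
Product: 6 6-(benzyloxy)-2-methoxy-4-(methoxymethoxy)-3-methylbenzaldehyde
Conditions: MeI (3 equiv), K2CO3 (2 equiv), DMF, 40 °C
Reagents that add atoms: iodomethane CI
Why: Williamson methylation of the last hydroxyl, which is chelated and hindered and therefore needs an excess of the small electrophile in a dipolar solvent, while nothing else in 5 is nucleophilic.

Step 5
Reactants: 7 2,4-dihydroxyacetophenone
Product: 8 4-(benzyloxy)-2-hydroxyacetophenone
Conditions: BnBr (1.05 equiv), K2CO3 (1.2 equiv), acetone, reflux
Reagents that add atoms: benzyl bromide BrCc1ccccc1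
Why: Williamson etherification in which the 2-hydroxyl is held in a hydrogen bond to the acetyl oxygen, so that weak base and one equivalent of BnBr alkylate only the 4-hydroxyl.

Step 6
Reactants: 6 6-(benzyloxy)-2-methoxy-4-(methoxymethoxy)-3-methylbenzaldehyde; 8 4-(benzyloxy)-2-hydroxyacetophenone
Product: 9 (E)-1-[4-(benzyloxy)-2-hydroxyphenyl]-3-[6-(benzyloxy)-2-methoxy-4-(methoxymethoxy)-3-methylphenyl]prop-2-en-1-one
Conditions: KOH (50% aq, excess), EtOH/THF, rt; then AcOH, 0 °C
Reagents that add atoms: none
Why: Claisen–Schmidt condensation of the acetophenone enolate with a non-enolisable aldehyde followed by E1cB loss of water to the conjugated E enone, with the two ortho substituents of ring B disfavouring closure of the 2'-hydroxychalcone to a flavanone.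

Step 7
Reactants: 9 the 2'-hydroxychalcone of step 6
Product: 11 7,6'-di-O-benzyl-4'-hydroxy-2'-methoxy-3'-methylisoflavone, via dimethyl acetal 10 (not isolated)
Conditions: Tl(NO3)3·3H2O (1.1 equiv), MeOH/HC(OMe)3, rt; filter; then 10% aq HCl, MeOH, reflux
Reagents that add atoms: none
Why: Oxidative 1,2-aryl migration of a 2'-hydroxychalcone, in which Tl(NO3)3 adds to the alkene with methanol at the β-carbon and electron-rich ring B shifts to the α-carbon as monovalent thallium leaves, gives acetal 10, which acid closes to ring C by attack of the 2'-hydroxyl on the acetal carbon and loss of two methanol molecules while the same acid cleaves the MOM acetal and leaves both benzyl ethers intact.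

Step 8
Reactants: 11 7,6'-di-O-benzyl-4'-hydroxy-2'-methoxy-3'-methylisoflavone; 12 isobutene
Product: 14 di-O-benzyl glycyrrhizaisoflavone C, via ortho-quinone methide 13 (not isolated)
Conditions: Ag2O (3 equiv), isobutene (large excess, condensed), 4 Å MS, CH2Cl2, sealed tube, dark, rt to 40 °C
Reagents that add atoms: none
Why: Ag2O takes two electrons and two protons from the only free phenol (phenoxyl radical at O4', then loss of a hydrogen from the C3' methyl) to give ortho-quinone methide 13 (C3'=CH2, C4'=O), which reacts as an electron-poor 1-oxadiene with isobutene in a polar, asynchronous inverse-demand hetero-Diels–Alder reaction. The closest known chemistry is the oxidative generation of ortho-quinone methides from ortho-methylphenols, methylphloroglucinol derivatives included, with Ag2O or DDQ and their capture by 1,1-disubstituted alkenes to give 2,2-dialkylchromans. Ring D closes in the cycloaddition itself as a six-membered [4+2] adduct, with C4''–C3'' and O–C2'' formed in one step and the C–C bond leading, and rearomatisation of ring B drives it. No stereocentre arises because C2'' carries two methyl groups. The step needs a quinone methide toward O4' only, which is secured because O2' is a methyl ether and O6' a benzyl ether and because the product has no free phenol and is inert to Ag2O. It also needs the quaternary carbon on oxygen, which the tertiary cation character at C2'' secures, and capture by the alkene ahead of self-dimerisation, which the large excess of liquid isobutene and the slow heterogeneous oxidation should secure.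

Step 9
Reactants: 14 di-O-benzyl glycyrrhizaisoflavone C
Product: 15 glycyrrhizaisoflavone C
Conditions: H2 (1 atm), Pd on carbon (10% Pd/C), EtOAc/MeOH, rt
Reagents that add atoms: none
Why: Hydrogenolysis of the two benzylic C–O bonds over Pd on carbon, in which the chroman ether, the methyl ether and the vinylogous-ester C2=C3 bond of the isoflavone should stay untouched if the reaction is stopped after uptake of two equivalents of H2.

**Compound list**
1 | 2-methylphloroglucinol (2-methylbenzene-1,3,5-triol) | Cc1c(O)cc(O)cc1O | starting material
2 | N,N-dimethyl-(2,4,6-trihydroxy-3-methylbenzylidene)iminium chloride | C[N+](C)=Cc1c(O)cc(O)c(C)c1O.[Cl-] | intermediate (not isolated)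
3 | 2,4,6-trihydroxy-3-methylbenzaldehyde | Cc1c(O)cc(O)c(C=O)c1O | intermediate
4 | 2,6-dihydroxy-4-(methoxymethoxy)-3-methylbenzaldehyde | COCOc1cc(O)c(C=O)c(O)c1C | intermediate
5 | 6-(benzyloxy)-2-hydroxy-4-(methoxymethoxy)-3-methylbenzaldehyde | COCOc1cc(OCc2ccccc2)c(C=O)c(O)c1C | intermediate
6 | 6-(benzyloxy)-2-methoxy-4-(methoxymethoxy)-3-methylbenzaldehyde | COCOc1cc(OCc2ccccc2)c(C=O)c(OC)c1C | intermediate
7 | 2,4-dihydroxyacetophenone | CC(=O)c1ccc(O)cc1O | starting material
8 | 4-(benzyloxy)-2-hydroxyacetophenone | CC(=O)c1ccc(OCc2ccccc2)cc1O | intermediate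
9 | (E)-1-[4-(benzyloxy)-2-hydroxyphenyl]-3-[6-(benzyloxy)-2-methoxy-4-(methoxymethoxy)-3-methylphenyl]prop-2-en-1-one | COCOc1cc(OCc2ccccc2)c(/C=C/C(=O)c2ccc(OCc3ccccc3)cc2O)c(OC)c1C | intermediate
10 | 1-[4-(benzyloxy)-2-hydroxyphenyl]-2-[6-(benzyloxy)-2-methoxy-4-(methoxymethoxy)-3-methylphenyl]-3,3-dimethoxypropan-1-one (racemic) | COCOc1cc(OCc2ccccc2)c(C(C(OC)OC)C(=O)c2ccc(OCc3ccccc3)cc2O)c(OC)c1C | intermediate (not isolated)
11 | 7,6'-di-O-benzyl-4'-hydroxy-2'-methoxy-3'-methylisoflavone, 7-(benzyloxy)-3-[6-(benzyloxy)-4-hydroxy-2-methoxy-3-methylphenyl]-4H-chromen-4-one | COc1c(C)c(O)cc(OCc2ccccc2)c1-c1coc2cc(OCc3ccccc3)ccc2c1=O | intermediate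
12 | isobutene (2-methylpropene) | C=C(C)C | starting material
13 | ortho-quinone methide of 11: 7-(benzyloxy)-3-[6-(benzyloxy)-2-methoxy-3-methylidene-4-oxocyclohexa-1,5-dien-1-yl]-4H-chromen-4-one | C=C1C(=O)C=C(OCc2ccccc2)C(-c2coc3cc(OCc4ccccc4)ccc3c2=O)=C1OC | intermediate (not isolated)
14 | di-O-benzyl glycyrrhizaisoflavone C, 7-(benzyloxy)-3-[7-(benzyloxy)-5-methoxy-2,2-dimethyl-3,4-dihydro-2H-chromen-6-yl]-4H-chromen-4-one | COc1c2c(cc(OCc3ccccc3)c1-c1coc3cc(OCc4ccccc4)ccc3c1=O)OC(C)(C)CC2 | intermediate
15 | glycyrrhizaisoflavone C, 7-hydroxy-3-(7-hydroxy-5-methoxy-2,2-dimethyl-3,4-dihydro-2H-chromen-6-yl)-4H-chromen-4-one | COc1c2c(cc(O)c1-c1coc3cc(O)ccc3c1=O)OC(C)(C)CC2 | target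

**Step count**
Total: 9 steps. Longest linear sequence: 8 steps (1, 2, 3, 4, 6, 7, 8, 9).

**Steps most likely to fail**

1. Step 8. The phenol of 11 has no oxygen donor ortho or para to the hydroxyl, so oxidation on the Ag2O surface may be slow or incomplete. The quinone methide may also be consumed by self-dimerisation, or by addition of unreacted phenol or traces of water, faster than the unactivated, volatile alkene adds. The fallback separates oxidation from cycloaddition; it sets out from 11 and returns at 14. Compound 11 is treated with DDQ (1.05 equiv) in CH2Cl2/MeOH at 0 °C. Hydride abstraction from the C3' methyl, which is activated by three ring oxygens, is followed by capture of the quinone methide by methanol and should give the isolable benzylic ether 7,6'-di-O-benzyl-4'-hydroxy-2'-methoxy-3'-(methoxymethyl)isoflavone F1. F1 is then heated with excess isobutene 12 in toluene in a sealed vessel at 140–150 °C. Thermal loss of methanol regenerates quinone methide 13 at a low stationary concentration, and the cycloaddition should give 14.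

2. Step 7. Tl(NO3)3 may over-oxidise or nitrate the very electron-rich ring B. The nitric acid set free may remove the MOM group early and expose a phenol to the oxidant. Oxidative cyclisation to an aurone may compete with aryl migration. The fallback uses an epoxide rearrangement; it sets out from 9 and returns at 11. The 2'-hydroxyl of 9 is capped (NaH, MOMCl, THF, 0 °C) to give the bis-MOM chalcone (E)-1-[4-(benzyloxy)-2-(methoxymethoxy)phenyl]-3-[6-(benzyloxy)-2-methoxy-4-(methoxymethoxy)-3-methylphenyl]prop-2-en-1-one F2, which avoids flavonol or aurone formation in the next operation. Weitz–Scheffer epoxidation (30% H2O2, NaOH, MeOH/THF, 0 °C to rt) should give the racemic trans-epoxide [4-(benzyloxy)-2-(methoxymethoxy)phenyl]{3-[6-(benzyloxy)-2-methoxy-4-(methoxymethoxy)-3-methylphenyl]oxiran-2-yl}methanone F3. BF3·OEt2 in CH2Cl2 at −20 °C opens the epoxide at the carbon next to ring B and the aroyl group shifts (Meinwald-type rearrangement). This should give 2-[6-(benzyloxy)-2-methoxy-4-(methoxymethoxy)-3-methylphenyl]-3-[4-(benzyloxy)-2-(methoxymethoxy)phenyl]-3-oxopropanal F4. HCl in MeOH at reflux then removes both MOM groups and cyclodehydrates to 11.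

3. Step 3. The two ortho hydroxyls of 4 may not be told apart well enough, so that benzylation also occurs at O2 or at both oxygens. The fallback reverses the logic from selective alkylation to selective dealkylation; it sets out from 4 and returns at 5. Both ortho hydroxyls are benzylated (BnBr 2.5 equiv, K2CO3, DMF, 60 °C) to give 2,6-bis(benzyloxy)-4-(methoxymethoxy)-3-methylbenzaldehyde F5. MgBr2·OEt2 (1.2 equiv) in toluene/Et2O at rt then cleaves one ortho benzyl ether through the magnesium chelate with the formyl oxygen. The C2 ether is twisted out of the ring plane between formyl and methyl, so it is the more basic and more strained and should be the one cleaved. The magnesium phenoxide chelate that forms stops a second cleavage, and the para MOM ether cannot chelate, so the product should be 5.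

Further compounds
F1 | step 8 | 7-(benzyloxy)-3-[6-(benzyloxy)-4-hydroxy-2-methoxy-3-(methoxymethyl)phenyl]-4H-chromen-4-one | COCc1c(O)cc(OCc2ccccc2)c(-c2coc3cc(OCc4ccccc4)ccc3c2=O)c1OC
F2 | step 7 | (E)-1-[4-(benzyloxy)-2-(methoxymethoxy)phenyl]-3-[6-(benzyloxy)-2-methoxy-4-(methoxymethoxy)-3-methylphenyl]prop-2-en-1-one | COCOc1cc(OCc2ccccc2)c(/C=C/C(=O)c2ccc(OCc3ccccc3)cc2OCOC)c(OC)c1C
F3 | step 7 | [4-(benzyloxy)-2-(methoxymethoxy)phenyl]{3-[6-(benzyloxy)-2-methoxy-4-(methoxymethoxy)-3-methylphenyl]oxiran-2-yl}methanone, trans, racemic (one enantiomer drawn) | COCOc1cc(OCc2ccccc2)c([C@@H]2[C@H](O2)C(=O)c2ccc(OCc3ccccc3)cc2OCOC)c(OC)c1C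
F4 | step 7 | 2-[6-(benzyloxy)-2-methoxy-4-(methoxymethoxy)-3-methylphenyl]-3-[4-(benzyloxy)-2-(methoxymethoxy)phenyl]-3-oxopropanal (racemic, enolisable) | COCOc1cc(OCc2ccccc2)c(C(C=O)C(=O)c2ccc(OCc3ccccc3)cc2OCOC)c(OC)c1C
F5 | step 3 | 2,6-bis(benzyloxy)-4-(methoxymethoxy)-3-methylbenzaldehyde | COCOc1cc(OCc2ccccc2)c(C=O)c(OCc2ccccc2)c1C
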